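**Retrosynthetic overview**

1. Ring C of the flavanone is cut at O-1–C-8a and C-4–C-4a: ring A becomes a 3-alkoxybenzyne (from the o-silylaryl triflate 26), and the O-1/C-2/C-3/C-4 chain with ring B becomes the (S)-β-silyloxy ester 10. One fluoride-triggered aryne insertion/acylation joins them and closes ring C with C-2 already set.
2. Enabling feature: the C-5 oxygen of ring A sits ortho to C-4a, so the aryne C-4a≡C-8a takes the alkoxide at C-8a and the negative charge at C-4a. O-1 and C-4 are 1,3-related (a β-oxy ester), so the aryl anion reaches the ester carbonyl through a six-membered transition state.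
3. Fragment with ring B: 2-bromo-3,4-dimethoxybenzaldehyde → geranylation → acetate aldol and oxidation → asymmetric transfer hydrogenation (sets C-2) → TMS ether.
4. Fragment with ring A: 2-hydroxy-4-methoxybenzaldehyde → MOM ether → Baeyer–Villiger → ortho-lithiation/prenylation → carbamate-directed ortho-silylation → triflate.
5. Ring order: rings A and B are bought as arenes; ring C is the only ring made (key step); removal of the MOM group ends the route.

Key step: step 14

Assumption: compounds 1, 2, 11 and 16 and all reagents are taken as commercial; "geranyl" means (2E)-3,7-dimethylocta-2,6-dien-1-yl and "prenyl" means 3-methylbut-2-en-1-yl throughout.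

**Route**

Step 1
Reactants: 1 2-bromo-3,4-dimethoxybenzaldehyde; 2 geranyl bromide
Product: 6 aldehyde 2-geranyl-3,4-dimethoxybenzaldehyde, via bromoaryl lithium α-amino alkoxide 3 (not isolated), via 2-lithioaryl lithium α-amino alkoxide 4 (not isolated), via 2-geranylaryl lithium α-amino alkoxide 5 (not isolated)
Conditions: LiN(Me)CH2CH2NMe2 (from the amine and n-BuLi), THF, −20 °C; n-BuLi, −78 °C; CuBr·SMe2 (10 mol%), 2, −78 → 0 °C; H2O, then cold aq. citric acid
Reagents that add atoms: geranyl bromide (2), BrC/C=C(\C)CCC=C(C)C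
Why: The formyl group is masked in the flask as its lithium α-amino alkoxide (in situ protection), bromine–lithium exchange then gives an aryllithium that undergoes copper-catalysed SN2 allylic substitution at the primary carbon of geranyl bromide, so the E-alkene is carried over unchanged and aqueous work-up returns the aldehyde.

Step 2
Reactants: 6 aldehyde 2-geranyl-3,4-dimethoxybenzaldehyde
Product: 7 ethyl (±)-3-(2-geranyl-3,4-dimethoxyphenyl)-3-hydroxypropanoate
Conditions: LiN(i-Pr)2, EtOAc, THF, −78 °C; then 6; AcOH quench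
Reagents that add atoms: ethyl acetate, CCOC(C)=O
Why: Aldol addition of the lithium enolate of ethyl acetate to the non-enolisable aldehyde, in which the carbinol centre is formed racemic on purpose because it is erased in step 3.

Step 3
Reactants: 7 ethyl (±)-3-(2-geranyl-3,4-dimethoxyphenyl)-3-hydroxypropanoate
Product: 8 ethyl 3-(2-geranyl-3,4-dimethoxyphenyl)-3-oxopropanoate
Conditions: Dess–Martin periodinane, NaHCO3, CH2Cl2, 0 °C → rt
Reagents that add atoms: none
Why: Dess–Martin oxidation of a secondary benzylic alcohol to the β-keto ester under buffered, neutral conditions that should leave both trisubstituted alkenes untouched.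

Step 4
Reactants: 8 ethyl 3-(2-geranyl-3,4-dimethoxyphenyl)-3-oxopropanoate
Product: 9 ethyl (3S)-3-(2-geranyl-3,4-dimethoxyphenyl)-3-hydroxypropanoate
Conditions: RuCl[(S,S)-TsDPEN](p-cymene) (1 mol%), HCO2H/Et3N (5:2), DMF, 30 °C
Reagents that add atoms: none
Why: Noyori asymmetric transfer hydrogenation, in which the (S,S)-TsDPEN ruthenium hydride attacks the aryl ketone face favoured by the CH–π contact between the aryl group and the η6-arene and should give the (S)-carbinol (O > aryl > CH2 > H) as for acetophenone-type substrates, while the isolated alkenes and the ester are inert.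

Step 5
Reactants: 9 ethyl (3S)-3-(2-geranyl-3,4-dimethoxyphenyl)-3-hydroxypropanoate
Product: 10 ethyl (3S)-3-(2-geranyl-3,4-dimethoxyphenyl)-3-(trimethylsilyloxy)propanoate
Conditions: TMSCl, imidazole, CH2Cl2, 0 °C; non-aqueous work-up, used directly
Reagents that add atoms: chlorotrimethylsilane (TMSCl), C[Si](C)(C)Cl
Why: Standard O-silylation that turns the alcohol into a masked alkoxide which fluoride can release in step 14 without any protic partner in the flask.

Step 6
Reactants: 11 2-hydroxy-4-methoxybenzaldehyde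
Product: 12 MOM aldehyde 4-methoxy-2-(methoxymethoxy)benzaldehyde
Conditions: MOMCl, i-Pr2NEt, CH2Cl2, 0 °C → rt
Reagents that add atoms: chloromethyl methyl ether (MOMCl), COCCl
Why: Williamson-type O-alkylation of the phenol, which installs the acetal that later directs ortho-lithiation and is the only group removed at the end.

Step 7
Reactants: 12 MOM aldehyde 4-methoxy-2-(methoxymethoxy)benzaldehyde
Product: 14 phenol 4-methoxy-2-(methoxymethoxy)phenol, via 4-methoxy-2-(methoxymethoxy)phenyl formate 13 (not isolated)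
Conditions: mCPBA, NaHCO3, CH2Cl2, 0 °C → rt; then K2CO3, MeOH, rt (argon)
Reagents that add atoms: 3-chloroperoxybenzoic acid (mCPBA), OOC(=O)c1cccc(Cl)c1
Why: Baeyer–Villiger oxidation in which the electron-rich aryl group migrates to give the aryl formate, which is cleaved in the same flask by methanolysis (Dakin-type conversion of an aldehyde into a phenol).

Step 8
Reactants: 14 phenol 4-methoxy-2-(methoxymethoxy)phenol
Product: 15 triisopropyl[4-methoxy-2-(methoxymethoxy)phenoxy]silane
Conditions: TIPSCl, imidazole, DMF, rt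
Reagents that add atoms: chlorotriisopropylsilane (TIPSCl), CC(C)[Si](Cl)(C(C)C)C(C)C
Why: O-silylation with a bulky group that neither coordinates the base nor exposes its own ortho position, so the next lithiation is steered away from this oxygen.

Step 9
Reactants: 15 triisopropyl[4-methoxy-2-(methoxymethoxy)phenoxy]silane; 16 prenyl bromide
Product: 18 triisopropyl[4-methoxy-2-(methoxymethoxy)-3-prenylphenoxy]silane, via 3-lithio aryl silyl ether 17 (not isolated)
Conditions: n-BuLi, TMEDA, THF, 0 °C; CuBr·SMe2 (10 mol%), 16, −78 °C → rt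
Reagents that add atoms: prenyl bromide (16), CC(C)=CCBr
Why: Directed ortho-metalation at the only ring position flanked by two coordinating groups (OMOM and OMe), followed by copper-catalysed SN2 allylation of the aryllithium with prenyl bromide.

Step 10
Reactants: 18 triisopropyl[4-methoxy-2-(methoxymethoxy)-3-prenylphenoxy]silane
Product: 19 phenol 4-methoxy-2-(methoxymethoxy)-3-prenylphenol
Conditions: TBAF, THF, 0 °C; aqueous work-up (argon)
Reagents that add atoms: none
Why: Fluoride-mediated cleavage of the Si–O bond, driven by the strength of the Si–F bond.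

Step 11
Reactants: 19 phenol 4-methoxy-2-(methoxymethoxy)-3-prenylphenol
Product: 20 carbamate 4-methoxy-2-(methoxymethoxy)-3-prenylphenyl N-isopropylcarbamate
Conditions: i-PrNCO, Et3N (cat.), CH2Cl2, rt
Reagents that add atoms: isopropyl isocyanate, CC(C)N=C=O
Why: Base-catalysed addition of the phenol to the isocyanate gives an N-isopropyl carbamate, a strong ortho-director that can later be removed by mild E1cB cleavage.

Step 12
Reactants: 20 carbamate 4-methoxy-2-(methoxymethoxy)-3-prenylphenyl N-isopropylcarbamate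
Product: 24 silyl carbamate 4-methoxy-2-(methoxymethoxy)-3-prenyl-6-(trimethylsilyl)phenyl N-isopropylcarbamate, via N-TBS carbamate 21 (not isolated), via 6-lithio N-TBS carbamate 22 (not isolated), via 6-trimethylsilyl N-TBS carbamate 23 (not isolated)
Conditions: TBSOTf, TMEDA, Et2O, 0 °C → rt; n-BuLi, TMEDA, −78 °C; TMSCl, −78 °C → rt; sat. aq. NH4Cl
Reagents that add atoms: chlorotrimethylsilane (TMSCl), C[Si](C)(C)Cl
Why: Directed ortho-metalation of the in situ N-silylated O-aryl carbamate, in which the carbamate delivers n-BuLi to its only free ortho position and TMSCl traps the aryllithium, the N–Si bond being hydrolysed on work-up.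

Step 13
Reactants: 24 silyl carbamate 4-methoxy-2-(methoxymethoxy)-3-prenyl-6-(trimethylsilyl)phenyl N-isopropylcarbamate
Product: 26 triflate 4-methoxy-2-(methoxymethoxy)-3-prenyl-6-(trimethylsilyl)phenyl trifluoromethanesulfonate, via 4-methoxy-2-(methoxymethoxy)-3-prenyl-6-(trimethylsilyl)phenol 25 (not isolated)
Conditions: Et2NH, DBU, MeCN, 40 °C; then PhNTf2, rt
Reagents that add atoms: N-phenylbis(trifluoromethanesulfonimide) (PhNTf2), O=S(=O)(N(c1ccccc1)S(=O)(=O)C(F)(F)F)C(F)(F)F
Why: E1cB cleavage of the N–H carbamate (the isocyanate is trapped by Et2NH as a urea) liberates the phenoxide, which is O-sulfonylated by PhNTf2 in the same flask to give the o-silylaryl triflate.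

Step 14
Reactants: 26 triflate 4-methoxy-2-(methoxymethoxy)-3-prenyl-6-(trimethylsilyl)phenyl trifluoromethanesulfonate; 10 ethyl (3S)-3-(2-geranyl-3,4-dimethoxyphenyl)-3-(trimethylsilyloxy)propanoate
Product: 30 MOM flavanone (2S)-2-(2-geranyl-3,4-dimethoxyphenyl)-7-methoxy-5-(methoxymethoxy)-6-prenylchroman-4-one, via 5-methoxy-3-(methoxymethoxy)-4-prenylbenzyne 27 (not isolated), via cesium alkoxide of the hydroxy ester 28 (not isolated), via aryl cesium adduct 29 (not isolated)
Conditions: CsF (3 equiv), 18-crown-6, THF, 0 °C → rt (CsF added to 10 and 26, 26 in slight excess)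
Reagents that add atoms: none
Why: Proposed new method: fluoride removes the trimethylsilyl group of 26 to give the 3-alkoxybenzyne 27 and also unmasks 10 as its cesium alkoxide 28; the alkoxide oxygen adds to the aryne carbon remote from the OMOM group (the future C-8a) and the resulting aryl anion 29, which sits ortho to OMOM at the future C-4a, attacks the ester carbonyl and expels ethoxide, so that the O-1–C-8a and C-4–C-4a bonds are made in one operation. The closest known reaction types are the fluoride-mediated annulation of arynes by salicylate esters to xanthones and the insertion of arynes into the N–C(=O) bond of β-lactams to give 2,3-dihydroquinolin-4-ones; an aliphatic β-silyloxy ester as the O,C-partner has not been shown. Ring C is the only ring closed, by a 6-exo-trig acyl substitution of the aryl anion on the ester. No stereocenter is created: C-2 comes from 10 and its C–O bond is never broken, so the (S) configuration should be retained. The step needs (a) regioselective addition, secured by the inductively withdrawing OMOM group next to the aryne, which makes the unhindered distal carbon the electrophilic one and places the anion beside the oxygen, (b) acylation faster than protonation of the aryl anion, secured by the silyl ether (no O–H in the flask) and by THF, and (c) no base-induced E1cB opening of the flavanone, secured by the expelled ethoxide being scavenged as EtOSiMe3 through silyl transfer from the next molecule of 10.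

Step 15
Reactants: 30 MOM flavanone (2S)-2-(2-geranyl-3,4-dimethoxyphenyl)-7-methoxy-5-(methoxymethoxy)-6-prenylchroman-4-one
Product: 31 target (2S)-2-(2-geranyl-3,4-dimethoxyphenyl)-5-hydroxy-7-methoxy-6-prenylchroman-4-one
Conditions: HCl (1 M in MeOH), THF, 0 °C → rt; aq. NaHCO3
Reagents that add atoms: none
Why: Acid-catalysed methanolysis of the MOM acetal, which should be fast for this peri ether because the liberated phenol is hydrogen-bonded to the C-4 carbonyl, while no bond to C-2 is touched and the configuration is kept.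

**Compound list**

1 | 2-bromo-3,4-dimethoxybenzaldehyde | COc1ccc(C=O)c(Br)c1OC | starting material
2 | geranyl bromide, (2E)-1-bromo-3,7-dimethylocta-2,6-diene | BrC/C=C(\C)CCC=C(C)C | starting material
3 | lithium α-amino alkoxide from 1 and LiN(Me)CH2CH2NMe2 (racemic at the carbinol carbon) | [Li]OC(N(C)CCN(C)C)c1ccc(OC)c(OC)c1Br | intermediate (not isolated)
4 | 2-lithio derivative of 3 | [Li]OC(N(C)CCN(C)C)c1ccc(OC)c(OC)c1[Li] | intermediate (not isolated)
5 | 2-geranyl lithium α-amino alkoxide | [Li]OC(N(C)CCN(C)C)c1ccc(OC)c(OC)c1C/C=C(\C)CCC=C(C)C | intermediate (not isolated)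
6 | 2-[(2E)-3,7-dimethylocta-2,6-dien-1-yl]-3,4-dimethoxybenzaldehyde | O=Cc1ccc(OC)c(OC)c1C/C=C(\C)CCC=C(C)C | intermediate
7 | ethyl (±)-3-(2-geranyl-3,4-dimethoxyphenyl)-3-hydroxypropanoate | CCOC(=O)CC(O)c1ccc(OC)c(OC)c1C/C=C(\C)CCC=C(C)C | intermediate
8 | ethyl 3-(2-geranyl-3,4-dimethoxyphenyl)-3-oxopropanoate | CCOC(=O)CC(=O)c1ccc(OC)c(OC)c1C/C=C(\C)CCC=C(C)C | intermediate
9 | ethyl (3S)-3-(2-geranyl-3,4-dimethoxyphenyl)-3-hydroxypropanoate | CCOC(=O)C[C@@H](c1ccc(OC)c(OC)c1C/C=C(\C)CCC=C(C)C)O | intermediate
10 | ethyl (3S)-3-(2-geranyl-3,4-dimethoxyphenyl)-3-(trimethylsilyloxy)propanoate | CCOC(=O)C[C@@H](c1ccc(OC)c(OC)c1C/C=C(\C)CCC=C(C)C)O[Si](C)(C)C | intermediate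
11 | 2-hydroxy-4-methoxybenzaldehyde | COc1ccc(C=O)c(O)c1 | starting material
12 | 4-methoxy-2-(methoxymethoxy)benzaldehyde | COCOc1cc(OC)ccc1C=O | intermediate
13 | 4-methoxy-2-(methoxymethoxy)phenyl formate | COCOc1cc(OC)ccc1OC=O | intermediate (not isolated)
14 | 4-methoxy-2-(methoxymethoxy)phenol | COCOc1cc(OC)ccc1O | intermediate
15 | triisopropyl[4-methoxy-2-(methoxymethoxy)phenoxy]silane | COCOc1cc(OC)ccc1O[Si](C(C)C)(C(C)C)C(C)C | intermediate
16 | prenyl bromide, 1-bromo-3-methylbut-2-ene | CC(C)=CCBr | starting material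
17 | 3-lithio derivative of 15 | COCOc1c([Li])c(OC)ccc1O[Si](C(C)C)(C(C)C)C(C)C | intermediate (not isolated)
18 | triisopropyl[4-methoxy-2-(methoxymethoxy)-3-(3-methylbut-2-en-1-yl)phenoxy]silane | COCOc1c(CC=C(C)C)c(OC)ccc1O[Si](C(C)C)(C(C)C)C(C)C | intermediate
19 | 4-methoxy-2-(methoxymethoxy)-3-(3-methylbut-2-en-1-yl)phenol | COCOc1c(CC=C(C)C)c(OC)ccc1O | intermediate
20 | 4-methoxy-2-(methoxymethoxy)-3-(3-methylbut-2-en-1-yl)phenyl N-isopropylcarbamate | COCOc1c(CC=C(C)C)c(OC)ccc1OC(=O)NC(C)C | intermediate
21 | N-(tert-butyldimethylsilyl) derivative of 20 | COCOc1c(CC=C(C)C)c(OC)ccc1OC(=O)N(C(C)C)[Si](C)(C)C(C)(C)C | intermediate (not isolated)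
22 | 6-lithio derivative of 21 | COCOc1c(CC=C(C)C)c(OC)cc([Li])c1OC(=O)N(C(C)C)[Si](C)(C)C(C)(C)C | intermediate (not isolated)
23 | 6-trimethylsilyl derivative of 21 | COCOc1c(CC=C(C)C)c(OC)cc([Si](C)(C)C)c1OC(=O)N(C(C)C)[Si](C)(C)C(C)(C)C | intermediate (not isolated)
24 | 4-methoxy-2-(methoxymethoxy)-3-(3-methylbut-2-en-1-yl)-6-(trimethylsilyl)phenyl N-isopropylcarbamate | COCOc1c(CC=C(C)C)c(OC)cc([Si](C)(C)C)c1OC(=O)NC(C)C | intermediate
25 | 4-methoxy-2-(methoxymethoxy)-3-(3-methylbut-2-en-1-yl)-6-(trimethylsilyl)phenol | COCOc1c(CC=C(C)C)c(OC)cc([Si](C)(C)C)c1O | intermediate (not isolated)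
26 | 4-methoxy-2-(methoxymethoxy)-3-(3-methylbut-2-en-1-yl)-6-(trimethylsilyl)phenyl trifluoromethanesulfonate | COCOc1c(CC=C(C)C)c(OC)cc([Si](C)(C)C)c1OS(=O)(=O)C(F)(F)F | intermediate
27 | 5-methoxy-3-(methoxymethoxy)-4-(3-methylbut-2-en-1-yl)benzyne (1,2-didehydrobenzene) | COCOC1=C(CC=C(C)C)C(OC)=CC#C1 | intermediate (not isolated)
28 | cesium (1S)-1-(2-geranyl-3,4-dimethoxyphenyl)-3-ethoxy-3-oxopropan-1-olate | CCOC(=O)C[C@@H](c1ccc(OC)c(OC)c1C/C=C(\C)CCC=C(C)C)O[Cs] | intermediate (not isolated)
29 | ethyl (3S)-3-[2-cesio-5-methoxy-3-(methoxymethoxy)-4-prenylphenoxy]-3-(2-geranyl-3,4-dimethoxyphenyl)propanoate | CCOC(=O)C[C@@H](c1ccc(OC)c(OC)c1C/C=C(\C)CCC=C(C)C)Oc1cc(OC)c(CC=C(C)C)c(OCOC)c1[Cs] | intermediate (not isolated)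
30 | (2S)-2-{2-[(2E)-3,7-dimethylocta-2,6-dien-1-yl]-3,4-dimethoxyphenyl}-7-methoxy-5-(methoxymethoxy)-6-(3-methylbut-2-en-1-yl)-2,3-dihydro-4H-chromen-4-one | COc1cc2c(c(OCOC)c1CC=C(C)C)C(=O)C[C@@H](c1ccc(OC)c(OC)c1C/C=C(\C)CCC=C(C)C)O2 | intermediate
31 | (2S)-2-{2-[(2E)-3,7-dimethylocta-2,6-dien-1-yl]-3,4-dimethoxyphenyl}-5-hydroxy-7-methoxy-6-(3-methylbut-2-en-1-yl)-2,3-dihydro-4H-chromen-4-one | COc1cc2c(c(O)c1CC=C(C)C)C(=O)C[C@@H](c1ccc(OC)c(OC)c1C/C=C(\C)CCC=C(C)C)O2 | target

**Step count and risks**

Total step count: 15 (steps 1–5 for the ring B fragment, steps 6–13 for the ring A fragment, steps 14 and 15 after the union).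
Longest linear sequence: 10 steps (11 → 31 through steps 6–15).

Steps most likely to fail:

1. Step 14 (proposed new method). The aryl anion may be protonated, or may deprotonate the ester α-position and eliminate the aryloxide, before it closes onto the ester. The alkoxide may also attack the sulfur of the triflate. Base-induced ring opening and re-closure of the flavanone would erode the configuration at C-2.
   Fallback (known chemistry): it sets out from aldehyde 6 and aryne precursor 26 and comes back at 30. Knoevenagel–Doebner condensation of 6 with malonic acid (pyridine, piperidine, 90 °C) should give (2E)-3-(2-geranyl-3,4-dimethoxyphenyl)prop-2-enoic acid F1. The known fluoride-promoted C–O insertion of arynes into carboxylic acids (F1, 26, CsF, THF, 125 °C, sealed tube) adds the carboxylate oxygen at the same aryne carbon and transfers the acyl group to the neighbouring carbon; it again makes the O-1–C-8a and C-4–C-4a bonds in one operation and should give (2E)-3-(2-geranyl-3,4-dimethoxyphenyl)-1-[2-hydroxy-4-methoxy-6-(methoxymethoxy)-5-prenylphenyl]prop-2-en-1-one F2. Oxa-Michael closure (NaOAc, EtOH, reflux) should give the racemic MOM flavanone F3. Kinetic resolution by asymmetric transfer hydrogenation (RuCl[(R,R)-TsDPEN](p-cymene), HCO2H/Et3N, EtOAc, rt, stopped near half conversion) should reduce the (2R)-enantiomer to the cis-(2R,4R)-flavan-4-ol F4 and leave the (2S)-flavanone 30, which continues with step 15.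

2. Step 12. The silyl triflate used for N-silylation may cleave the MOM acetal, and the base may remove a benzylic–allylic proton of the prenyl group instead of the ring proton.
   Fallback: it sets out from phenol 19 and comes back at silyl phenol 25. Carbamoylation (ClC(O)NEt2, NaH, THF) should give 4-methoxy-2-(methoxymethoxy)-3-prenylphenyl N,N-diethylcarbamate F5, which needs no silyl triflate. Directed ortho-metalation (s-BuLi, TMEDA, THF, −78 °C; TMSCl) should give 4-methoxy-2-(methoxymethoxy)-3-prenyl-6-(trimethylsilyl)phenyl N,N-diethylcarbamate F6. Reductive cleavage (LiAlH4, THF, 0 °C → rt) should give 25, isolated this time, which is converted into 26 with PhNTf2 and Et3N as in the second half of step 13.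

3. Step 1. Butyllithium may add to the transiently masked formyl group, the bromine–lithium exchange may be incomplete, and the allylic bromide may be attacked at its tertiary end (linalyl-type isomer).
   Fallback: it sets out from 1 and comes back at 6. Acetalisation (ethylene glycol, TsOH, toluene, reflux with water removal) should give 2-(2-bromo-3,4-dimethoxyphenyl)-1,3-dioxolane F7. Bromine–lithium exchange (n-BuLi, THF, −78 °C), transmetalation with one equivalent of CuBr·SMe2 and allylation with 2 should give 2-(2-geranyl-3,4-dimethoxyphenyl)-1,3-dioxolane F8. Mild hydrolysis (PPTS, acetone/H2O, rt) should return 6.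

Further compounds
F1 | step 14 | (2E)-3-(2-geranyl-3,4-dimethoxyphenyl)prop-2-enoic acid | OC(=O)/C=C/c1ccc(OC)c(OC)c1C/C=C(\C)CCC=C(C)C
F2 | step 14 | (2E)-3-(2-geranyl-3,4-dimethoxyphenyl)-1-[2-hydroxy-4-methoxy-6-(methoxymethoxy)-5-prenylphenyl]prop-2-en-1-one | COCOc1c(CC=C(C)C)c(OC)cc(O)c1C(=O)/C=C/c1ccc(OC)c(OC)c1C/C=C(\C)CCC=C(C)C
F3 | step 14 | racemic 2-(2-geranyl-3,4-dimethoxyphenyl)-7-methoxy-5-(methoxymethoxy)-6-prenylchroman-4-one | COc1cc2c(c(OCOC)c1CC=C(C)C)C(=O)CC(c1ccc(OC)c(OC)c1C/C=C(\C)CCC=C(C)C)O2
F4 | step 14 | (2R,4R)-2-(2-geranyl-3,4-dimethoxyphenyl)-7-methoxy-5-(methoxymethoxy)-6-prenylchroman-4-ol | COc1cc2c(c(OCOC)c1CC=C(C)C)[C@H](O)C[C@H](c1ccc(OC)c(OC)c1C/C=C(\C)CCC=C(C)C)O2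
F5 | step 12 | 4-methoxy-2-(methoxymethoxy)-3-prenylphenyl N,N-diethylcarbamate | COCOc1c(CC=C(C)C)c(OC)ccc1OC(=O)N(CC)CC
F6 | step 12 | 4-methoxy-2-(methoxymethoxy)-3-prenyl-6-(trimethylsilyl)phenyl N,N-diethylcarbamate | COCOc1c(CC=C(C)C)c(OC)cc([Si](C)(C)C)c1OC(=O)N(CC)CC
F7 | step 1 | 2-(2-bromo-3,4-dimethoxyphenyl)-1,3-dioxolane | COc1ccc(C2OCCO2)c(Br)c1OC
F8 | step 1 | 2-(2-geranyl-3,4-dimethoxyphenyl)-1,3-dioxolane | COc1ccc(C2OCCO2)c(C/C=C(\C)CCC=C(C)C)c1OC
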